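**Retrosynthetic overview**

1. Target 27 ⇐ bromo epoxy enyne 25 (step 17). The oxane ring (O, C9, C10, C11, C12, C13) is made last, by bromonium-triggered ring expansion of the 9,10-epoxide onto the 12E-alkene with bromide return at C10. One operation forms C13–O, C12–Br and C10–Br and fixes C10, C12 and C13.
2. Enabling feature: in that ring both carbons β to oxygen (C10, C12) carry Br anti to the C–O bond of their neighbour (C9, C13) and are separated only by the C11 methylene. The ring is therefore Br⁺ and Br⁻ added across a 9,10-epoxide and a 12,13-alkene; the C8 bromide beside C9 steers bromide to C10.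
3. 25 ⇐ allylic alcohol 22 (Sharpless epoxidation, then SN2 bromide at C8) ⇐ Nozaki–Hiyama–Kishi union (C8–C9) of bicyclic aldehyde 16 with (1E,4E)-1-iodohepta-1,4-diene 21.
4. 16 ⇐ 2,5-dioxabicyclo[2.2.1]heptane ester 15 ⇐ ring contraction of α-triflyloxy δ-lactone 13 (O–C7 bond) ⇐ oxolane triol 9 (O–C6 bond, 5-exo epoxide opening) ⇐ 2-deoxy-L-ribose. Sugar C1–C5 become C6–C2 of the target; C7/C8 come from a Wittig reagent and C1 from the Ohira–Bestmann reagent.
5. Ring order: oxolane C3–O–C6 (step 7), oxolane C4–O–C7 closing the bicycle (step 10), oxane C9–O–C13 (step 17).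

Key step: step 17

Remark: locants C1–C15 are those of the target chain (C1≡C2–C3 … C15H3) and are used for all intermediates.
Assumption: BDSB (bromodiethylsulfonium bromopentachloroantimonate) is used as a ready-made reagent (from Et2S, Br2 and SbCl5); 2-deoxy-L-ribose, (2E)-1-bromopent-2-ene and ethynylmagnesium bromide are taken as commercial.

**Route**

Step 1
Reactants: 1 2-deoxy-L-ribose
Product: 2 2-deoxy-3,4-O-isopropylidene-L-erythro-pentopyranose
Conditions: 2-methoxypropene, PPTS (cat.), EtOAc, 0 °C → rt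
Reagents that add atoms: 2-methoxypropene, COC(C)=C
Why: Acid-catalysed acetonide formation traps the cis-3,4-diol of the pyranose form as the dioxolane and leaves the lactol free for olefination; no stereocentre is made, since C3 and C4 of the target come unchanged from the sugar.

Step 2
Reactants: 2 2-deoxy-3,4-O-isopropylidene-L-erythro-pentopyranose
Product: 3 methyl (2E)-4-[(4R,5S)-5-(hydroxymethyl)-2,2-dimethyl-1,3-dioxolan-4-yl]but-2-enoate
Conditions: Ph3P=CHCO2Me, PhCO2H (cat.), THF, 60 °C
Reagents that add atoms: methyl (triphenylphosphoranylidene)acetate, COC(=O)C=P(c1ccccc1)(c1ccccc1)c1ccccc1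
Why: Wittig olefination of the lactol through its open-chain aldehyde with a stabilised ylide should give the (E)-enoate (C7, C8) and release the former ring oxygen as the primary C2 hydroxyl.

Step 3
Reactants: 3 methyl (2E)-4-[(4R,5S)-5-(hydroxymethyl)-2,2-dimethyl-1,3-dioxolan-4-yl]but-2-enoate
Product: 4 methyl (2E)-4-[(4R,5R)-5-formyl-2,2-dimethyl-1,3-dioxolan-4-yl]but-2-enoate
Conditions: Dess–Martin periodinane, CH2Cl2, 0 °C → rt
Reagents that add atoms: none
Why: Dess–Martin oxidation converts the primary alcohol into the aldehyde under non-basic conditions that should leave the epimerisable cis-dioxolane centre C3 and the enoate untouched.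

Step 4
Reactants: 4 methyl (2E)-4-[(4R,5R)-5-formyl-2,2-dimethyl-1,3-dioxolan-4-yl]but-2-enoate
Product: 5 methyl (2E)-4-[(4R,5S)-5-ethynyl-2,2-dimethyl-1,3-dioxolan-4-yl]but-2-enoate
Conditions: dimethyl (1-diazo-2-oxopropyl)phosphonate, NaOMe, THF, −78 °C; then 4, −78 → 0 °C
Reagents that add atoms: dimethyl (1-diazo-2-oxopropyl)phosphonate, CC(=O)C(=[N+]=[N-])P(=O)(OC)OC
Why: Seyferth–Gilbert homologation with the Ohira–Bestmann reagent, with the diazophosphonate anion pre-formed at low temperature, should turn the aldehyde into the terminal alkyne (C1) faster than the cis-dioxolane aldehyde epimerises at C3.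

Step 5
Reactants: 5 methyl (2E)-4-[(4R,5S)-5-ethynyl-2,2-dimethyl-1,3-dioxolan-4-yl]but-2-enoate
Product: 6 (2E)-4-[(4R,5S)-5-ethynyl-2,2-dimethyl-1,3-dioxolan-4-yl]but-2-en-1-ol
Conditions: DIBAL-H (2.5 equiv), CH2Cl2, −78 °C; Rochelle salt
Reagents that add atoms: none
Why: 1,2-Reduction of the enoate with DIBAL-H gives the (E)-allylic alcohol needed for hydroxyl-directed epoxidation, the alkyne and the acetonide being inert at −78 °C.

Step 6
Reactants: 6 (2E)-4-[(4R,5S)-5-ethynyl-2,2-dimethyl-1,3-dioxolan-4-yl]but-2-en-1-ol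
Product: 7 [(2S,3S)-3-{[(4R,5S)-5-ethynyl-2,2-dimethyl-1,3-dioxolan-4-yl]methyl}oxiran-2-yl]methanol
Conditions: Ti(OiPr)4 (10 mol%), L-(+)-DET (12 mol%), t-BuOOH, 4 Å MS, CH2Cl2, −20 °C
Reagents that add atoms: tert-butyl hydroperoxide, CC(C)(C)OO
Why: Katsuki–Sharpless asymmetric epoxidation of an (E)-allylic alcohol is reagent-controlled, and L-(+)-diethyl tartrate should give the (2S,3S)-epoxy alcohol whose two carbons become C6 (after inversion in step 7) and C7 (after inversion in step 10).

Step 7
Reactants: 7 [(2S,3S)-3-{[(4R,5S)-5-ethynyl-2,2-dimethyl-1,3-dioxolan-4-yl]methyl}oxiran-2-yl]methanol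
Product: 9 (1S)-1-[(2R,4R,5S)-5-ethynyl-4-hydroxyoxolan-2-yl]ethane-1,2-diol, via epoxy triol 8 (not isolated)
Conditions: CSA (10 mol%), MeOH, 0 °C → rt
Reagents that add atoms: none
Why: Acid-catalysed transketalisation frees the C3 hydroxyl, which opens the epoxide 5-exo at C6 (the carbon remote from the CH2OH group) with inversion, so the new oxolane should carry its side chain cis to the C4 hydroxyl while C7 keeps the epoxide configuration.

Step 8
Reactants: 9 (1S)-1-[(2R,4R,5S)-5-ethynyl-4-hydroxyoxolan-2-yl]ethane-1,2-diol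
Product: 12 (1R,4R,5R,7S)-7-ethynyl-4-hydroxy-2,6-dioxabicyclo[3.2.1]octan-3-one, via hydroxy aldehyde 10 (not isolated), via lactol 11 (not isolated)
Conditions: TEMPO (20 mol%), PhI(OAc)2 (2.5 equiv), CH2Cl2, rt
Reagents that add atoms: none
Why: TEMPO/PhI(OAc)2 oxidative lactonisation of the 1,5-diol oxidises only the primary C8 alcohol, the aldehyde is trapped by the cis C4 hydroxyl as a lactol and oxidised on to the δ-lactone, a temporary ring that masks C4–OH and leaves the C7 hydroxyl as the only free one.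

Step 9
Reactants: 12 (1R,4R,5R,7S)-7-ethynyl-4-hydroxy-2,6-dioxabicyclo[3.2.1]octan-3-one
Product: 13 (1R,4R,5R,7S)-7-ethynyl-3-oxo-2,6-dioxabicyclo[3.2.1]octan-4-yl trifluoromethanesulfonate
Conditions: Tf2O, pyridine, CH2Cl2, −30 °C
Reagents that add atoms: trifluoromethanesulfonic anhydride, O=S(=O)(OS(=O)(=O)C(F)(F)F)C(F)(F)F
Why: O-Sulfonylation of the single free hydroxyl gives the α-triflyloxy lactone with retention at C7 and installs the leaving group for the ring contraction.

Step 10
Reactants: 13 (1R,4R,5R,7S)-7-ethynyl-3-oxo-2,6-dioxabicyclo[3.2.1]octan-4-yl trifluoromethanesulfonate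
Product: 15 methyl (1R,3S,4R,6S)-6-ethynyl-2,5-dioxabicyclo[2.2.1]heptane-3-carboxylate, via hydroxy triflate ester 14 (not isolated)
Conditions: K2CO3, MeOH, −20 → 0 °C
Reagents that add atoms: methanol, CO
Why: Ring contraction of an α-triflyloxy δ-lactone: methoxide opens the lactone to the methyl ester and the released C4 alkoxide displaces the α-triflate in a 5-exo-tet SN2 with inversion at C7, closing the second oxolane and thus the 2,5-dioxabicyclo[2.2.1]heptane with the ester endo (the alkoxide/sulfonate closure used for 2′,4′-bridged nucleoside sugars).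

Step 11
Reactants: 15 methyl (1R,3S,4R,6S)-6-ethynyl-2,5-dioxabicyclo[2.2.1]heptane-3-carboxylate
Product: 16 (1R,3S,4R,6S)-6-ethynyl-2,5-dioxabicyclo[2.2.1]heptane-3-carbaldehyde
Conditions: DIBAL-H (1.1 equiv), CH2Cl2, −78 °C; Rochelle salt; used crude
Reagents that add atoms: none
Why: Partial reduction of the α-alkoxy methyl ester with DIBAL-H at −78 °C should stop at the aldehyde through the chelated hemiacetal aluminate, without touching C7.

Step 12
Reactants: 17 (2E)-1-bromopent-2-ene; 18 ethynylmagnesium bromide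
Product: 19 (4E)-hept-4-en-1-yne
Conditions: CuBr·SMe2 (5 mol%), THF, 0 °C → rt
Reagents that add atoms: none
Why: Copper(I)-catalysed coupling of an alkynyl Grignard reagent with a primary allylic bromide at the α-carbon should give the skipped enyne with the E geometry retained.

Step 13
Reactants: 19 (4E)-hept-4-en-1-yne
Product: 21 (1E,4E)-1-iodohepta-1,4-diene, via alkenylzirconocene chloride 20 (not isolated)
Conditions: Cp2Zr(H)Cl, THF, rt; then I2, 0 °C
Reagents that add atoms: iodine, II
Why: Hydrozirconation adds Zr–H syn across the terminal alkyne (Zr at the terminus, the 1,2-disubstituted alkene untouched) and iodinolysis with retention gives the (E)-vinyl iodide.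

Step 14
Reactants: 16 (1R,3S,4R,6S)-6-ethynyl-2,5-dioxabicyclo[2.2.1]heptane-3-carbaldehyde; 21 (1E,4E)-1-iodohepta-1,4-diene
Product: 22 (1R,2E,5E)-1-[(1R,3R,4R,6S)-6-ethynyl-2,5-dioxabicyclo[2.2.1]heptan-3-yl]octa-2,5-dien-1-ol
Conditions: CrCl2 (4 equiv), NiCl2 (1 mol%), DMSO, rt
Reagents that add atoms: none
Why: Nozaki–Hiyama–Kishi coupling: the alkenylchromium(III) species formed with retention of E geometry adds only to the aldehyde, and polar Felkin–Anh control (C7–O bond anti to the nucleophile, attack past H and not past the bridgehead C6) should favour the 8R alcohol with the new hydroxyl anti to the C7 oxygen.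

Step 15
Reactants: 22 (1R,2E,5E)-1-[(1R,3R,4R,6S)-6-ethynyl-2,5-dioxabicyclo[2.2.1]heptan-3-yl]octa-2,5-dien-1-ol
Product: 23 (R)-[(1R,3R,4R,6S)-6-ethynyl-2,5-dioxabicyclo[2.2.1]heptan-3-yl]{(2S,3S)-3-[(2E)-pent-2-en-1-yl]oxiran-2-yl}methanol
Conditions: Ti(OiPr)4 (1.0 equiv), L-(+)-DIPT (1.2 equiv), t-BuOOH (2 equiv), 4 Å MS, CH2Cl2, −20 °C
Reagents that add atoms: tert-butyl hydroperoxide, CC(C)(C)OO
Why: Sharpless epoxidation of a secondary (E)-allylic alcohol: with L-(+)-DIPT the 8R carbinol is the fast-reacting matched case and should give the erythro epoxy alcohol, so C9 and C10 are set by the reagent on the allylic 9,10-alkene only, while any 8S epimer from step 14 reacts slowly and is left behind.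

Step 16
Reactants: 23 (R)-[(1R,3R,4R,6S)-6-ethynyl-2,5-dioxabicyclo[2.2.1]heptan-3-yl]{(2S,3S)-3-[(2E)-pent-2-en-1-yl]oxiran-2-yl}methanol
Product: 25 (1R,3S,4R,6S)-3-[(S)-bromo{(2R,3S)-3-[(2E)-pent-2-en-1-yl]oxiran-2-yl}methyl]-6-ethynyl-2,5-dioxabicyclo[2.2.1]heptane, via C8 triflate 24 (not isolated)
Conditions: Tf2O, 2,6-lutidine, CH2Cl2, −78 °C; then n-Bu4NBr, −78 → 0 °C
Reagents that add atoms: tetrabutylammonium bromide, CCCC[N+](CCCC)(CCCC)CCCC.[Br-]
Why: Triflate formation followed by SN2 displacement with bromide inverts C8 to the spatial arrangement of the target, and the cold, buffered medium should keep the oxirane closed.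

Step 17
Reactants: 25 (1R,3S,4R,6S)-3-[(S)-bromo{(2R,3S)-3-[(2E)-pent-2-en-1-yl]oxiran-2-yl}methyl]-6-ethynyl-2,5-dioxabicyclo[2.2.1]heptane
Product: 27 (1R,3S,4R,6S)-3-[(R)-bromo{(2R,3R,5S,6R)-3,5-dibromo-6-ethyloxan-2-yl}methyl]-6-ethynyl-2,5-dioxabicyclo[2.2.1]heptane, via epoxonium salt 26 (not isolated)
Conditions: BDSB (1.1 equiv), MeNO2, −25 °C, 5 min; then n-Bu4NBr (3 equiv), −25 → 0 °C
Reagents that add atoms: bromodiethylsulfonium bromopentachloroantimonate (BDSB), CC[S+](Br)CC.Cl[Sb-](Cl)(Cl)(Cl)(Cl)Br; tetrabutylammonium bromide, CCCC[N+](CCCC)(CCCC)CCCC.[Br-]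
Why: Proposed new method: BDSB should transfer Br⁺ to the electron-rich 12,13-alkene (the propargylic-ether alkyne is far less nucleophilic) and, its counter-ion being non-nucleophilic, the bromonium ion should be opened anti at C13 by the epoxide oxygen (attack at C12 would need an oxetane-fused oxonium ion) to give the 1-oxoniabicyclo[3.1.0]hexane 26, which the bromide added afterwards opens by SN2 at the ring-fusion carbon C10, expanding the oxirane to the oxane; the closest known reaction types are the BDSB ring-expanding bromoetherification of homoallylic cyclic ethers through bicyclic oxonium ions, bromonium-initiated epoxide-opening cascades and the halide opening of trialkyloxonium ions. The oxane is closed at the O–C13 bond by an endo opening of the bromonium ion (5-endo for the transient five-membered oxonium ring, which becomes the six-membered C9–O–C13 ring once bromide cuts O–C10). C12 and C13 follow from anti addition to the E alkene (Br and ethyl trans), C13 relative to C9 from the ethyl group taking the convex face of the [3.1.0] epoxonium ion anti to the apex carbon C9 (this is the 2,6-cis oxane), and C10 from inversion of the trans-epoxide, so all four ring substituents should end up equatorial. The step needs bromide to attack C10 and not C9 or C13: of the three carbons on the oxonium oxygen only C10 has no C–Br neighbour (C9 is flanked by the C8 bromide, C13 by the new C12 bromide), the same inductive and steric bias that sends nucleophiles to C3 of 2,3-epoxy alcohol derivatives, and the strained three-ring C–O bonds are cut before the C13–O bond. Vicinal dibromide formation is avoided because free bromide is added only after the bromonium donor has been consumed.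

**Compound list**

1 | 2-deoxy-L-ribose ((3R,4S), drawn as the open-chain aldehyde) | O=CC[C@@H](O)[C@@H](O)CO | starting material
2 | 2-deoxy-3,4-O-isopropylidene-L-erythro-pentopyranose (lactol, anomer mixture) | OC1C[C@H]2OC(C)(C)O[C@H]2CO1 | intermediate
3 | methyl (2E)-4-[(4R,5S)-5-(hydroxymethyl)-2,2-dimethyl-1,3-dioxolan-4-yl]but-2-enoate | OC[C@@H]1OC(C)(C)O[C@@H]1C/C=C/C(=O)OC | intermediate
4 | methyl (2E)-4-[(4R,5R)-5-formyl-2,2-dimethyl-1,3-dioxolan-4-yl]but-2-enoate | O=C[C@@H]1OC(C)(C)O[C@@H]1C/C=C/C(=O)OC | intermediate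
5 | methyl (2E)-4-[(4R,5S)-5-ethynyl-2,2-dimethyl-1,3-dioxolan-4-yl]but-2-enoate | C#C[C@@H]1OC(C)(C)O[C@@H]1C/C=C/C(=O)OC | intermediate
6 | (2E)-4-[(4R,5S)-5-ethynyl-2,2-dimethyl-1,3-dioxolan-4-yl]but-2-en-1-ol | C#C[C@@H]1OC(C)(C)O[C@@H]1C/C=C/CO | intermediate
7 | [(2S,3S)-3-{[(4R,5S)-5-ethynyl-2,2-dimethyl-1,3-dioxolan-4-yl]methyl}oxiran-2-yl]methanol | C#C[C@@H]1OC(C)(C)O[C@@H]1C[C@@H]2O[C@H]2CO | intermediate
8 | epoxy triol: (2R,3S)-1-[(2S,3S)-3-(hydroxymethyl)oxiran-2-yl]pent-4-yne-2,3-diol | C#C[C@H](O)[C@H](O)C[C@@H]1O[C@H]1CO | intermediate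
9 | (1S)-1-[(2R,4R,5S)-5-ethynyl-4-hydroxyoxolan-2-yl]ethane-1,2-diol | C#C[C@@H]1O[C@H](C[C@H]1O)[C@@H](O)CO | intermediate
10 | hydroxy aldehyde: (2R)-2-[(2R,4R,5S)-5-ethynyl-4-hydroxyoxolan-2-yl]-2-hydroxyacetaldehyde | C#C[C@@H]1O[C@H](C[C@H]1O)[C@@H](O)C=O | intermediate
11 | lactol: (1R,4R,5R,7S)-7-ethynyl-2,6-dioxabicyclo[3.2.1]octane-3,4-diol (C3 epimers) | C#C[C@@H]1O[C@@H]2C[C@H]1OC(O)[C@@H]2O | intermediate
12 | (1R,4R,5R,7S)-7-ethynyl-4-hydroxy-2,6-dioxabicyclo[3.2.1]octan-3-one | C#C[C@@H]1O[C@@H]2C[C@H]1OC(=O)[C@@H]2O | intermediate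
13 | (1R,4R,5R,7S)-7-ethynyl-3-oxo-2,6-dioxabicyclo[3.2.1]octan-4-yl trifluoromethanesulfonate | C#C[C@@H]1O[C@@H]2C[C@H]1OC(=O)[C@@H]2OS(=O)(=O)C(F)(F)F | intermediate
14 | hydroxy triflate ester: methyl (2R)-2-[(2R,4R,5S)-5-ethynyl-4-hydroxyoxolan-2-yl]-2-[(trifluoromethanesulfonyl)oxy]acetate | C#C[C@@H]1O[C@H](C[C@H]1O)[C@@H](OS(=O)(=O)C(F)(F)F)C(=O)OC | intermediate
15 | methyl (1R,3S,4R,6S)-6-ethynyl-2,5-dioxabicyclo[2.2.1]heptane-3-carboxylate | C#C[C@@H]1O[C@@H]2C[C@H]1O[C@@H]2C(=O)OC | intermediate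
16 | (1R,3S,4R,6S)-6-ethynyl-2,5-dioxabicyclo[2.2.1]heptane-3-carbaldehyde | C#C[C@@H]1O[C@@H]2C[C@H]1O[C@@H]2C=O | intermediate
17 | (2E)-1-bromopent-2-ene | CC/C=C/CBr | starting material
18 | ethynylmagnesium bromide | C#C[Mg]Br | starting material
19 | (4E)-hept-4-en-1-yne | C#CC/C=C/CC | intermediate
20 | chlorobis(cyclopentadienyl)[(1E,4E)-hepta-1,4-dien-1-yl]zirconium | CC/C=C/C/C=C/[Zr](Cl)(C1C=CC=C1)C1C=CC=C1 | intermediate
21 | (1E,4E)-1-iodohepta-1,4-diene | CC/C=C/C/C=C/I | intermediate
22 | (1R,2E,5E)-1-[(1R,3R,4R,6S)-6-ethynyl-2,5-dioxabicyclo[2.2.1]heptan-3-yl]octa-2,5-dien-1-ol (8R allylic alcohol) | C#C[C@@H]1O[C@@H]2C[C@H]1O[C@@H]2[C@H](O)/C=C/C/C=C/CC | intermediate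
23 | (R)-[(1R,3R,4R,6S)-6-ethynyl-2,5-dioxabicyclo[2.2.1]heptan-3-yl]{(2S,3S)-3-[(2E)-pent-2-en-1-yl]oxiran-2-yl}methanol (erythro epoxy alcohol, trans-epoxide) | C#C[C@@H]1O[C@@H]2C[C@H]1O[C@@H]2[C@H](O)[C@@H]3O[C@H]3C/C=C/CC | intermediate
24 | C8 triflate of 23 (same configuration at C8, C9, C10) | C#C[C@@H]1O[C@@H]2C[C@H]1O[C@@H]2[C@H](OS(=O)(=O)C(F)(F)F)[C@@H]3O[C@H]3C/C=C/CC | intermediate
25 | (1R,3S,4R,6S)-3-[(S)-bromo{(2R,3S)-3-[(2E)-pent-2-en-1-yl]oxiran-2-yl}methyl]-6-ethynyl-2,5-dioxabicyclo[2.2.1]heptane (C8 inverted, Br placed as in the target) | C#C[C@@H]1O[C@@H]2C[C@H]1O[C@@H]2[C@@H](Br)[C@@H]3O[C@H]3C/C=C/CC | intermediate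
26 | epoxonium salt: 1-oxoniabicyclo[3.1.0]hexane with O⁺ bonded to C9, C10 and C13, Br on C12, ethyl on C13 anti to C9; bromopentachloroantimonate counter-ion | C#C[C@@H]1O[C@@H]2C[C@H]1O[C@@H]2[C@@H](Br)[C@H]3[C@@H]4C[C@H](Br)[C@@H](CC)[O+]34.Cl[Sb-](Cl)(Cl)(Cl)(Cl)Br | intermediate
27 | (1R,3S,4R,6S)-3-[(R)-bromo{(2R,3R,5S,6R)-3,5-dibromo-6-ethyloxan-2-yl}methyl]-6-ethynyl-2,5-dioxabicyclo[2.2.1]heptane (CNP0139964.2) | C#C[C@@H]1O[C@@H]2C[C@H]1O[C@@H]2[C@@H](Br)[C@@H]1O[C@H](CC)[C@@H](Br)C[C@H]1Br | target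

**Step count and risks**

Total: 17 steps. Longest linear sequence: 15 steps (1–11 and 14–17); steps 12–13 make the side-chain fragment.

Steps most likely to fail:

1. Step 17 (proposed new method). Halide may add to the bromonium ion before the weakly nucleophilic epoxide oxygen engages in the 5-endo mode (vicinal dihalide formation). The epoxonium ion may be opened at C9 through participation of the C8 bromine, or at C13 giving the vicinal dibromide, or be trapped by diethyl sulfide or by chloride from the antimonate. Fallback with known chemistry, from 25 to 27: the oxirane is opened by bromide at C10 with inversion (Li2NiBr4, THF, 0 °C; attack remote from the C8 bromide) to give bromohydrin F1. The C9 hydroxyl of F1 is then closed onto the 12,13-alkene by bromoetherification (2,4,4,6-tetrabromocyclohexa-2,5-dienone, CH2Cl2, −78 → 0 °C; anti addition, 6-endo mode). The oxolane isomer from 5-exo closure would have to be separated, and the sequence comes back to the route at 27.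

2. Step 16. Substitution at the hindered C8, flanked by the endo face of the bicycle and the oxirane, may lag behind bromide opening of the oxirane or ionisation of the triflate with ring-oxygen participation. Fallback, from 23 to 27, with the C–Br bond at C8 made last: the C8 hydroxyl is silylated (TBSOTf, 2,6-lutidine) to give silyl ether F2. The oxane is then built on F2 by the bromonium/bromide sequence of step 17 (or its stepwise variant under point 1) to give oxane silyl ether F3; this relies on the same unproven cascade, here without the C8 bromine that could interfere. TBAF gives oxane alcohol F4, and an Appel-type bromination with inversion (CBr4, P(n-Oct)3, toluene, 70 °C) returns to the route at 27.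

3. Step 10. β-Elimination of triflate across C6–C7, epimerisation at C7 or intermolecular attack by methoxide may outrun closure of the strained [2.2.1] ring. Fallback, from 12 to 15: lactone methanolysis (Et3N, MeOH) gives dihydroxy ester F5. An intramolecular Mitsunobu etherification (PPh3, DIAD, THF) then activates the α-hydroxy ester carbinol C7, which the C4 hydroxyl displaces with inversion; activation at C4 cannot lead to ring closure because the side chain lies on the face of the leaving group. The sequence comes back at 15.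

**Further compounds**

F1 | step 17 | bromohydrin: 8,10-dibromo-9-ol with C8, C9, C10 as in the target and the 12E-alkene intact | C#C[C@@H]1O[C@@H]2C[C@H]1O[C@@H]2[C@@H](Br)[C@H](O)[C@H](Br)C/C=C/CC
F2 | step 16 | silyl ether: C8 O-tert-butyldimethylsilyl ether of 23 | C#C[C@@H]1O[C@@H]2C[C@H]1O[C@@H]2[C@H](O[Si](C)(C)C(C)(C)C)[C@@H]3O[C@H]3C/C=C/CC
F3 | step 16 | oxane silyl ether: 10,12-dibromo oxane of the target with OTBS in place of Br at C8 (C8 configured as in 23) | C#C[C@@H]1O[C@@H]2C[C@H]1O[C@@H]2[C@H](O[Si](C)(C)C(C)(C)C)[C@@H]1O[C@H](CC)[C@@H](Br)C[C@H]1Br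
F4 | step 16 | oxane alcohol: C8 alcohol from F3 | C#C[C@@H]1O[C@@H]2C[C@H]1O[C@@H]2[C@H](O)[C@@H]1O[C@H](CC)[C@@H](Br)C[C@H]1Br
F5 | step 10 | dihydroxy ester: methyl (2R)-2-[(2R,4R,5S)-5-ethynyl-4-hydroxyoxolan-2-yl]-2-hydroxyacetate | C#C[C@@H]1O[C@H](C[C@H]1O)[C@@H](O)C(=O)OC
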